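**Plan**

- Retrosynthesis: the two O-benzyl groups and the propionyl group of ring A (aryl–acyl bond) come off last. Ring A is then cut at the two bonds that join its methyl-bearing carbon and its benzyl-bearing carbon to the two outer hydroxylated carbons, giving 1-arylpentan-3-one 9 and malonyl dichloride 10.
- Enabling feature: in ring A the C(CH3) and C(CH2Ar) atoms flank one C–OH, which is the alpha-carbon/carbonyl/alpha-carbon array of the pentan-3-one. The remaining C(OH)–CH–C(OH) triad is a malonyl unit.
- The ketone chain of 9 is cut at its former C=C (Horner–Wadsworth–Emmons) back to aldehyde 6. Ring B goes back through O-benzylation, formylation, para-O-methylation and C-propionylation to 2-methylphloroglucinol.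
- Forward: ring B is purchased as an arene and decorated (steps 1–4), the five-carbon ketone chain is attached (steps 5–6), ring A is the only ring constructed (step 7), then ring A is propionylated and the benzyl ethers are removed (steps 8–9).
- Stereochemistry: the target has no stereocentre. The E double bond of 8 is the only stereo element on the way and is erased in step 6.

Key step: step 7

Assumption (chemistry): the first acylation in step 7 is taken as unselective between the two alpha carbons of 9, so both pyranones (11, 12) and both dioxo esters (13, 14) are carried as intermediates; all four converge on 15.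

**Route**

Step 1
Reactants: 1 2-methylphloroglucinol; 2 propionyl chloride
Product: 3 1-(2,4,6-trihydroxy-3-methylphenyl)propan-1-one
Conditions: 2 (1.1 equiv), AlCl3 (3 equiv), PhNO2/CH2Cl2, 0 °C to rt; aq. HCl
Reagents that add atoms: none
Why: Friedel–Crafts acylation of a very electron-rich arene whose two open carbons are equivalent, and the first acyl group deactivates the ring toward a second acylation.

Step 2
Reactants: 3 1-(2,4,6-trihydroxy-3-methylphenyl)propan-1-one
Product: 4 1-(2,6-dihydroxy-4-methoxy-3-methylphenyl)propan-1-one
Conditions: Me2SO4 (1.0 equiv), K2CO3 (1.1 equiv), acetone, rt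
Reagents that add atoms: dimethyl sulfate, COS(=O)(=O)OC
Why: Williamson-type O-methylation in which the hydroxyl para to the carbonyl, the only one not hydrogen-bonded to it, should ionise and alkylate first, with one equivalent of Me2SO4 limiting over-methylation.

Step 3
Reactants: 4 1-(2,6-dihydroxy-4-methoxy-3-methylphenyl)propan-1-one
Product: 5 2,4-dihydroxy-6-methoxy-5-methyl-3-propanoylbenzaldehyde
Conditions: Cl2CHOMe (1.5 equiv), TiCl4 (2.5 equiv), CH2Cl2, 0 °C; then 1 M HCl
Reagents that add atoms: dichloromethyl methyl ether, COC(Cl)Cl; water, O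
Why: Rieche formylation at the single unsubstituted ring carbon, which lies ortho to a phenol and to the methoxy group; a Vilsmeier reagent is avoided because ortho-hydroxyaryl ketones can be diverted to chromones.

Step 4
Reactants: 5 2,4-dihydroxy-6-methoxy-5-methyl-3-propanoylbenzaldehyde
Product: 6 2,4-bis(benzyloxy)-6-methoxy-5-methyl-3-propanoylbenzaldehyde
Conditions: BnBr (2.5 equiv), K2CO3 (3 equiv), DMF, 60 °C
Reagents that add atoms: benzyl bromide, BrCc1ccccc1
Why: Williamson etherification of both chelated phenols under polar aprotic conditions; every ring carbon is already substituted, so C-benzylation could only occur with loss of aromaticity.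

Step 5
Reactants: 6 2,4-bis(benzyloxy)-6-methoxy-5-methyl-3-propanoylbenzaldehyde; 7 diethyl (2-oxobutyl)phosphonate
Product: 8 (E)-1-[2,4-bis(benzyloxy)-6-methoxy-5-methyl-3-propanoylphenyl]pent-1-en-3-one
Conditions: 7 (1.2 equiv), LiCl, DBU, MeCN, rt
Reagents that add atoms: none
Why: Horner–Wadsworth–Emmons olefination under Masamune–Roush conditions, in which the stabilised keto phosphonate attacks the aldehyde and leaves the hindered aryl ketone alone, giving the E-enone.

Step 6
Reactants: 8 (E)-1-[2,4-bis(benzyloxy)-6-methoxy-5-methyl-3-propanoylphenyl]pent-1-en-3-one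
Product: 9 1-[2,4-bis(benzyloxy)-6-methoxy-5-methyl-3-propanoylphenyl]pentan-3-one
Conditions: H2 (1 atm), Pd/C, 2,2'-bipyridyl (0.5 equiv), EtOAc/MeOH, rt
Reagents that add atoms: none
Why: catalytic hydrogenation of the enone C=C over palladium on carbon poisoned with a nitrogen base, a known way to saturate alkenes while suppressing hydrogenolysis of aryl benzyl ethers and reduction of ketones.

Step 7
Reactants: 9 1-[2,4-bis(benzyloxy)-6-methoxy-5-methyl-3-propanoylphenyl]pentan-3-one; 10 malonyl dichloride
Product: 15 1-{2,6-bis(benzyloxy)-4-methoxy-3-methyl-5-[(2,4,6-trihydroxy-3-methylphenyl)methyl]phenyl}propan-1-one, via 6-arylethyl-5-methyl pyranone 11 (not isolated), via 5-arylmethyl-6-ethyl pyranone 12 (not isolated), via 4-methyl dioxo ester 13 (not isolated), via 4-arylmethyl dioxo ester 14 (not isolated)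
Conditions: 10 (1.1 equiv), CH2Cl2, 0 to 40 °C, evaporate; NaOMe (4 equiv), MeOH, 50 °C, evaporate; NaH (4 equiv), THF, reflux, argon; 1 M HCl, 0 °C
Reagents that add atoms: none
Why: Proposed new method: malonyl dichloride should C-acylate either enol of the dialkyl ketone of 9, and the resulting 3,5-dioxoacyl chloride should lactonise through the enol oxygen to a 4-hydroxypyran-2-one (11 or 12). Methoxide then opens the lactone to the methyl 3,5-dioxoalkanoate (13 or 14), and once methanol is removed NaH generates the polyanion whose terminal carbanion, the second alpha carbon of the original ketone, attacks the ester in a 6-(enolendo)-exo-trig Claisen closure; loss of methoxide and enolisation of the cyclohexane-1,3,5-trione to the arene make the closure irreversible. The closest known reaction types are the condensation of malonyl dichloride with ketones or their enol ethers to 4-hydroxypyran-2-ones, the related Effenberger-type cyclisation to bicyclic triones, the methoxide opening of such pyranones to 3,5-dioxo esters and the base-induced Claisen cyclisation of 3,5-dioxoalkanoates to phloroglucinols; what is new is running them as one operation on an unactivated open-chain dialkyl ketone. No stereocentre is formed and the first acylation needs no regiocontrol, because the only cyclisation open to either dioxo ester is the six-membered Claisen closure (other C–C closures would give four-membered rings and O-attack merely re-forms a pyranone), so both branches end in the same ring A. The selectivity required is reaction at the dialkyl ketone instead of the aryl ketone of ring B; it should follow from the two flanking benzyloxy groups, which twist that carbonyl out of the ring plane and retard its enolisation, helped by using close to one equivalent of 10, while ring B has no free carbon and no free phenol to be acylated.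

Step 8
Reactants: 15 1-{2,6-bis(benzyloxy)-4-methoxy-3-methyl-5-[(2,4,6-trihydroxy-3-methylphenyl)methyl]phenyl}propan-1-one
Product: 16 1-{2,6-bis(benzyloxy)-4-methoxy-3-methyl-5-[(2,4,6-trihydroxy-3-methyl-5-propanoylphenyl)methyl]phenyl}propan-1-one
Conditions: (EtCO)2O (1.1 equiv), BF3·OEt2 (3 equiv), CH2Cl2/1,4-dioxane, 0 °C to rt; then aq. MeOH, 40 °C
Reagents that add atoms: propionic anhydride, CCC(=O)OC(=O)CC
Why: Friedel–Crafts C-acylation at the only free aromatic carbon of the electron-rich rings, the ring A carbon between two hydroxyls, with ring B fully substituted and the monodentate Lewis acid BF3 not expected to strip the benzyl ethers at room temperature.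

Step 9
Reactants: 16 1-{2,6-bis(benzyloxy)-4-methoxy-3-methyl-5-[(2,4,6-trihydroxy-3-methyl-5-propanoylphenyl)methyl]phenyl}propan-1-one
Product: 17 1-{2,6-dihydroxy-4-methoxy-3-methyl-5-[(2,4,6-trihydroxy-3-methyl-5-propanoylphenyl)methyl]phenyl}propan-1-one (CNP0215809.0)
Conditions: H2 (1 atm), Pd/C, EtOAc/MeOH, rt
Reagents that add atoms: none
Why: hydrogenolysis of the two aryl benzyl ethers over palladium on carbon, under which the aryl ketones, chelated by ortho hydroxyls, and the aryl methyl ether should remain untouched.

**Compound list**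

1 | 2-methylphloroglucinol (2-methylbenzene-1,3,5-triol) | Cc1c(O)cc(O)cc1O | starting material
2 | propionyl chloride | CCC(=O)Cl | starting material
3 | 1-(2,4,6-trihydroxy-3-methylphenyl)propan-1-one | CCC(=O)c1c(O)cc(O)c(C)c1O | intermediate
4 | 1-(2,6-dihydroxy-4-methoxy-3-methylphenyl)propan-1-one | CCC(=O)c1c(O)cc(OC)c(C)c1O | intermediate
5 | 2,4-dihydroxy-6-methoxy-5-methyl-3-propanoylbenzaldehyde | CCC(=O)c1c(O)c(C)c(OC)c(C=O)c1O | intermediate
6 | 2,4-bis(benzyloxy)-6-methoxy-5-methyl-3-propanoylbenzaldehyde | CCC(=O)c1c(OCc2ccccc2)c(C)c(OC)c(C=O)c1OCc1ccccc1 | intermediate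
7 | diethyl (2-oxobutyl)phosphonate | CCC(=O)CP(=O)(OCC)OCC | starting material
8 | (E)-1-[2,4-bis(benzyloxy)-6-methoxy-5-methyl-3-propanoylphenyl]pent-1-en-3-one | CCC(=O)/C=C/c1c(OC)c(C)c(OCc2ccccc2)c(C(=O)CC)c1OCc1ccccc1 | intermediate
9 | 1-[2,4-bis(benzyloxy)-6-methoxy-5-methyl-3-propanoylphenyl]pentan-3-one | CCC(=O)CCc1c(OC)c(C)c(OCc2ccccc2)c(C(=O)CC)c1OCc1ccccc1 | intermediate
10 | malonyl dichloride | O=C(Cl)CC(=O)Cl | starting material
11 | 6-{2-[2,4-bis(benzyloxy)-6-methoxy-5-methyl-3-propanoylphenyl]ethyl}-4-hydroxy-5-methyl-2H-pyran-2-one | CCC(=O)c1c(OCc2ccccc2)c(C)c(OC)c(CCC2=C(C)C(O)=CC(=O)O2)c1OCc1ccccc1 | intermediate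
12 | 5-{[2,4-bis(benzyloxy)-6-methoxy-5-methyl-3-propanoylphenyl]methyl}-6-ethyl-4-hydroxy-2H-pyran-2-one | CCC(=O)c1c(OCc2ccccc2)c(C)c(OC)c(CC2=C(CC)OC(=O)C=C2O)c1OCc1ccccc1 | intermediate
13 | methyl 7-[2,4-bis(benzyloxy)-6-methoxy-5-methyl-3-propanoylphenyl]-4-methyl-3,5-dioxoheptanoate (racemic, labile C4) | CCC(=O)c1c(OCc2ccccc2)c(C)c(OC)c(CCC(=O)C(C)C(=O)CC(=O)OC)c1OCc1ccccc1 | intermediate
14 | methyl 4-{[2,4-bis(benzyloxy)-6-methoxy-5-methyl-3-propanoylphenyl]methyl}-3,5-dioxoheptanoate (racemic, labile C4) | CCC(=O)c1c(OCc2ccccc2)c(C)c(OC)c(CC(C(=O)CC)C(=O)CC(=O)OC)c1OCc1ccccc1 | intermediate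
15 | 1-{2,6-bis(benzyloxy)-4-methoxy-3-methyl-5-[(2,4,6-trihydroxy-3-methylphenyl)methyl]phenyl}propan-1-one | Cc1c(O)cc(O)c(Cc2c(OC)c(C)c(OCc3ccccc3)c(C(=O)CC)c2OCc2ccccc2)c1O | intermediate
16 | 1-{2,6-bis(benzyloxy)-4-methoxy-3-methyl-5-[(2,4,6-trihydroxy-3-methyl-5-propanoylphenyl)methyl]phenyl}propan-1-one | CCC(=O)c1c(O)c(C)c(O)c(Cc2c(OC)c(C)c(OCc3ccccc3)c(C(=O)CC)c2OCc2ccccc2)c1O | intermediate
17 | 1-{2,6-dihydroxy-4-methoxy-3-methyl-5-[(2,4,6-trihydroxy-3-methyl-5-propanoylphenyl)methyl]phenyl}propan-1-one | CCC(=O)c1c(O)c(C)c(O)c(Cc2c(O)c(C(=O)CC)c(O)c(C)c2OC)c1O | target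

**Step count**

Total: 9 steps. Longest linear sequence: 9 steps (1 to 17).

**Steps most likely to fail**

1. Step 7 (key annulation). The acylation may stall at O-acylated or doubly acylated material, methoxide may cleave the 2-substituted 1,3-diketone by retro-Claisen fragmentation faster than the ring closes, and the polyphenolate may be oxidised by traces of air. The fallback uses known chemistry only, gives up the annulation and builds the diarylmethane bond instead; it sets out from aldehyde 6 together with triol 1 and returns to the route at 15. NaBH4 in THF/MeOH at 0 °C should reduce only the aldehyde of 6, the flanked aryl ketone being far slower, to 1-[2,6-bis(benzyloxy)-3-(hydroxymethyl)-4-methoxy-5-methylphenyl]propan-1-one F1. This 2,4,6-trialkoxybenzyl alcohol should ionise with catalytic p-toluenesulfonic acid in MeCN at rt, and the cation should be captured by an excess of 1 at one of its two equivalent free carbons (Friedel–Crafts benzylation), giving 15 directly.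

2. Step 8 (propionylation of ring A). O-acylation may compete with C-acylation, the Lewis acid may detach benzyl groups that then alkylate ring A, and acid may cause migration of the trialkoxybenzyl group. The fallback sets out from 15 and returns at 16 by a Hoesch reaction: propionitrile, HCl gas and ZnCl2 in Et2O at 0 °C should give the ketiminium salt 1-{3-[2,4-bis(benzyloxy)-6-methoxy-5-methyl-3-propanoylbenzyl]-2,4,6-trihydroxy-5-methylphenyl}propan-1-iminium chloride F2, which warm water hydrolyses to 16. The nitrilium electrophile does not leave phenol esters behind, and no anhydride or boron Lewis acid is present to cleave the benzyl ethers.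

3. Step 2 (mono-O-methylation). Methylation may run on to the dimethyl ether or occur at a chelated hydroxyl. The fallback sets out from 3 and returns at 4 by inverting the logic: exhaustive methylation (excess Me2SO4, K2CO3, acetone, reflux) to 1-(2,4,6-trimethoxy-3-methylphenyl)propan-1-one F3, then BCl3 in CH2Cl2 at 0 °C to rt. BCl3 should cleave only the two methoxy groups ortho to the carbonyl through chelation and leave the para methoxy group, giving 4.

**Further compounds**

F1 | step 7 | 1-[2,6-bis(benzyloxy)-3-(hydroxymethyl)-4-methoxy-5-methylphenyl]propan-1-one | CCC(=O)c1c(OCc2ccccc2)c(C)c(OC)c(CO)c1OCc1ccccc1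
F2 | step 8 | 1-{3-[2,4-bis(benzyloxy)-6-methoxy-5-methyl-3-propanoylbenzyl]-2,4,6-trihydroxy-5-methylphenyl}propan-1-iminium chloride | CCC(=[NH2+])c1c(O)c(C)c(O)c(Cc2c(OC)c(C)c(OCc3ccccc3)c(C(=O)CC)c2OCc2ccccc2)c1O.[Cl-]
F3 | step 2 | 1-(2,4,6-trimethoxy-3-methylphenyl)propan-1-one | CCC(=O)c1c(OC)cc(OC)c(C)c1OC
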